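The spring run stood on its plateau by the first reading at 4.00 min, and its last reading shows 62 % bis adduct and 5 % substrate. With the rest read as single product, the coupling partner attached comes to 157 % of the substrate charged, against 156 % charged, so within the scatter of 1.5 percentage points the charged partner sits on the substrate.

all flasks: substrate 0.050 M
- spring: coupling partner 0.078 M; run made earlier
- autumn: coupling partner 0.14 M; run made earlier
- teal: coupling partner 0.0600 M; time 1.5 h
- green: coupling partner 0.100 M; time 1.5 h

- spring (time / min: bis adduct / %, substrate / %): 4.00: 61, 2; 12.0: 63, 6; 20.0: 63, 7; 30.0: 60, 5; 50.0: 62, 5
- autumn (time / min: bis adduct / %, substrate / %): 4.00: 102, 3; 6.00: 101, 1; 12.0: 99, 0; 25.0: 99, 0; 50.0: 101, 0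

(readings scatter by 1.5 percentage points)

- which of these holds the largest part of the substrate at the end of teal (bis adduct / single product / substrate)
- which of these holds the largest part of the substrate at the end of green (bis adduct / single product / substrate)
- amount of bis adduct at the end of green, in percent of the substrate charged

- a reading or a percentage of bis adduct counts all its forms, free or not

Each substrate has two sites. The site fill f, coupling partner charged over 2 times the substrate charged, is the share of sites that the charge can occupy; in teal it is 0.600. If the sites fill independently, with g the open share, then:

substrate = g × g
single product = 2 × f × g
bis adduct = f × f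

Spring has f = 0.780, which gives 60.8 % bis adduct and 4.84 % substrate, close to the readings.

Now teal in slow motion. At first, single product grows with f and bis adduct only with its square. At f = 0.5, single product stands at 50.0 % and bis adduct at 25.0 %. Coupling partner is the limiting reagent in teal, since f is below 1, so the run stops at f = 0.600. The time allowed, 1.5 h, is 22.5 times the 4.00 min of the spring plateau, so the end of teal should read:

substrate 16.0 %, single product 48.0 %, bis adduct 36.0 %

Single product leads. Green has f = 1.00, and the square gives 100 % bis adduct.

The forecast reads spring the same way, “This distribution matches two independent sites”. It names single product for teal and bis adduct for green, but allows for a slow tail at the exact balance and so stands lower on green, at 98 %.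

The flask gives 47.3 % single product in teal, ahead of 36.3 % bis adduct and 16.3 % substrate, and 99.8 % bis adduct in green.

    coupling partner + single product → bis adduct (k = 2.00 L mol⁻¹ s⁻¹)
    crystals ⇌ bis adduct, rate k2*(cs2 - [bis adduct]) while solid is left; crystals form when [bis adduct] > cs2 (solubility = 3.20 mM, k = 0.159 s⁻¹)
    substrate + coupling partner → single product (k = 3.87 L mol⁻¹ s⁻¹)
    coupling partner → decomposition product (k = 1.14 × 10⁻⁵ s⁻¹)

The step from single product has about half the constant of the step from substrate, as two independent sites require. A neighbouring flask, green with 0.040 M coupling partner, has f = 0.400, which reckons to 36.0 % substrate, 48.0 % single product and 16.0 % bis adduct. That flask holds 36 % substrate, 47.5 % single product and 16.3 % bis adduct.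

(All runs stem from a simulated flask for an exercise; noise was put on by code.)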